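- The autumn run at 35 °C had made 96.0 target per catalyst charged by 2.50 h, a turnover count n (percent target over percent catalyst), and the noon run at 0 °C had reached 72.5 by 12.0 h.

| flask | starting material | second substrate | partner | free catalyst | temperature | remark | time |
|---|---|---|---|---|---|---|---|
| noon | 0.20 M | 0.25 equiv | 0.70 equiv | 0.2 mol% | 0 °C | run made earlier |  |
| autumn | 0.20 M | 1 equiv | 0.70 equiv | 0.2 mol% | 35 °C | run made earlier |  |
| dawn | 0.20 M | 0.50 equiv | 0.35 equiv | 0.2 mol% | 0 °C | run made earlier |  |
| alpha | 0.20 M | 0.500 equiv | 0.700 equiv | 0.2 mol% | 5 °C |  | 20 h |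
| beta | 0.20 M | 0.500 equiv | 0.700 equiv | 0.2 mol% | 35 °C |  | 20 h |
| delta | 0.20 M | 0.500 equiv | 0.700 equiv | 0.2 mol% | 65 °C |  | 20 h |

| run | time / h | target / % | starting material / % |
|---|---|---|---|
| noon | 0.833 | 2.0 | 98.8 |
| noon | 2.50 | 4.3 | 95.3 |
| noon | 4.00 | 7.3 | 93.3 |
| noon | 6.00 | 9.2 | 90.6 |
| noon | 10.0 | 13.7 | 86.9 |
| noon | 12.0 | 14.5 | 85.1 |
| autumn | 0.417 | 6.7 | 93.8 |
| autumn | 0.833 | 12.0 | 88.5 |
| autumn | 1.33 | 15.3 | 85.0 |
| autumn | 2.00 | 17.9 | 82.0 |
| autumn | 2.50 | 19.2 | 80.8 |
| dawn | 2.50 | 4.2 | 96.1 |
| dawn | 5.00 | 7.6 | 92.4 |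
| dawn | 8.00 | 10.1 | 89.1 |
| dawn | 10.0 | 12.6 | 87.5 |
| dawn | 12.0 | 13.7 | 86.3 |

(standard deviation of a reading: 0.3 percentage points)

- what was read earlier has a scatter of 0.3 percentage points, one standard deviation
- a reading or a percentage of target counts all its forms, free or not

1. which flask leads in amount of target, in percent of the starting material charged ("all alike" within 1.5 percentage points) (alpha / beta / delta / all alike)
2. how much target is there at the end, in percent of the starting material charged: alpha
3. how much target is there at the end, in percent of the starting material charged: beta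
4. how much target is there at the end, in percent of the starting material charged: delta

- The level comes first. If each target takes one partner, partner is the limiting reagent, and the turnover ceiling N is 350, partner charged over catalyst charged, in noon, autumn, alpha, beta and delta, which is 70.0% target.
- The autumn curve starts with a turnover rate of 80.3 h⁻¹ and has bent to 13.0 h⁻¹ by its last readings. Yet autumn's n stands well below N, so this knee is not the level.
- Noon's last stretch runs at a turnover rate of 4.42 h⁻¹, while autumn passes a like count at 33.2 h⁻¹. That is a factor of 7.52 at like n, a rough one, as autumn also holds more second substrate.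
- This reckoning holds alpha to noon's late slope, which ends it near n = 108, or 21.6%.
- Beta, on autumn's late slope, could reach 324, but that slope is still falling. The midpoint between stopping and holding gives 210, or 42.0%.
- Delta, one similar step of heat higher, is reckoned to cover the distance to N in about 2.60 h at that scaled slope, well inside 20 h. So this reckoning puts delta on the ceiling, ahead of beta and alpha.
- The forecast differs, naming alpha with 29%, 14% and 7% for alpha, beta and delta, on the view that “final yield falls as temperature rises”.
- The flasks give 19.6% in alpha, 44.1% in beta and 67.5% in delta, so delta leads.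

    partner + catalyst intermediate A → free catalyst + target (k = 32.0 L mol⁻¹ min⁻¹, Ea = 38.0 kJ mol⁻¹)
    second substrate + free catalyst ⇌ catalyst intermediate B (K = 5.80 L mol⁻¹, k = 2.50 L mol⁻¹ min⁻¹, Ea = 48.0 kJ mol⁻¹, ΔH = −77.0 kJ mol⁻¹)
    partner + catalyst intermediate B → free catalyst + second product (k = 55.0 L mol⁻¹ min⁻¹, Ea = 47.0 kJ mol⁻¹)
    starting material + free catalyst ⇌ catalyst intermediate A (K = 60.0 L mol⁻¹, k = 1.20 L mol⁻¹ min⁻¹, Ea = 46.0 kJ mol⁻¹, ΔH = −8.00 kJ mol⁻¹)
    free catalyst + target ⇌ idle complex (K = 240 L mol⁻¹, k = 0.140 L mol⁻¹ min⁻¹, Ea = 49.0 kJ mol⁻¹, ΔH = −15.0 kJ mol⁻¹)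
    (constants at 5 °C)

- Delta made 338 turnovers to target and 12.3 to second product, which together meet N = 350, with partner at 0% after 20.0 h. With the temperature taken off the step that binds starting material and free catalyst into catalyst intermediate A, the gap between delta and alpha falls from 48 percentage points to 0.61 points. A neighbour of beta with 0.8 mol% free catalyst has a ceiling of 87.5. Its partner stands at 0%, and 68.5 turnovers went to target and 19.0 to second product.

The earlier runs and the new flask come from a simulation with made-up constants, and the scatter is random.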